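The data were computed with made-up constants, and the scatter is random.

The species read in the dawn run cannot be the whole of that closed flask: at 0.250 d they sum to 71.0% of the substrate charged.

the same everywhere: substrate 0.099 M; catalyst 0.2 mol%
- dawn: reagent 1.2 equiv; added ligand 0.50 mM; run made earlier
- flask: reagent 1.20 equiv; added ligand 1.0 mM; time 15 d

dawn run (percent of the substrate charged)

| time / d | isomer of the product A / % | target / % | substrate / % |
|---|---|---|---|
| 0.250 | 20.0 | 16.5 | 34.5 |
| 0.500 | 28.0 | 16.0 | 29.0 |
| 1.25 | 44.1 | 11.4 | 22.6 |
| 3.00 | 60.0 | 7.7 | 18.2 |

(standard deviation of a reading: 1 percentage point)

- the analysis behind the earlier runs scatters by 1 percentage point, standard deviation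
- no earlier run changes the charge of added ligand; that part of a forecast is a guess

- ratio of isomer of the product A to target at 5.0 min
- ratio of isomer of the product A to target at 5.0 h
- ratio of isomer of the product A to target at 15 d
- which of isomer of the product A and target there is more of at 15 d

Read down the rows of the dawn run, the missing material runs from 29.0% to 27.0%, 21.9% and 14.1%, which is a fall to half. Target, in the same rows, also falls to half. Dividing each row's missing material by its target gives 1.76, 1.69, 1.92 and 1.83, so the missing material follows target rather than the clock. The mean of these readings, 1.80, is the hidden share: the amount of missing material standing beside each unit of target.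

Now follow one molecule. Once it is in the family of target and missing form, its chance of being seen as target is 0.357. The column of isomer of the product A is therefore better held against the family than against target. That ratio reads 0.440 and 0.651 in the first two rows of the dawn run, and a straight line through them meets zero time at 0.228. My own reckoning takes this as the ratio at 5.0 min, assuming that the missing form is still empty then, which the readings cannot show. It also carries the hidden share unchanged to the new flask, which is a guess, since the ligand charge differs.

The forecast gives 0.65 at 5.0 min, 0.95 at 5.0 h and 15 at 15 d, with isomer of the product A ahead, and its early figure stands above mine: “That intercept is the early ratio, with the two products forming in comparable amounts.”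

The new flask gives 0.136, 0.850 and 11.4, with isomer of the product A ahead.

    substrate + reagent ⇌ target (K = 10.0 /M, k = 3.99 /M/h)
    substrate + reagent ⇌ isomer of the product A (K = 114 /M, k = 0.495 /M/h)
    target + catalyst ⇌ isomer of the product A + catalyst, rate k3*[catalyst]*[target] forward; the back reaction follows from the equilibrium constant (k = 642 /M/h)
    target ⇌ isomer of the product B (K = 1.91, k = 0.712 /h)
    catalyst + added ligand ⇌ idle complex (K = 3860 /M, k = 579 /M/h)

The early ratio lies below both estimates. The missing form is isomer of the product B, and the step joining it to target, taken alone and both ways together, relaxes with a half-life of 0.639 h, short against 15 d. At 15.0 d the new flask holds target 5.85%, so the hidden share expects 10.5% of isomer of the product B, and 11.2% stands there. The neighbouring flask, charged with 0.480 equiv of reagent, holds target 2.99% at that time. The same reckoning expects 5.38%, and its isomer of the product B reads 5.71%.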